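**Retrosynthetic overview**

1. Labels (phenalen-1-one numbering of the core): ring B = C1(=O)–C2–C3(OH)–C3a–C9b–C9a; ring C = C3a=C4(ring D)–C5–C6(Me)–C6a–C9b; ring A = C6a–C7(O-aryl)–C8–C9(OH)–C9a–C9b; ring D = the 2,6-dioxygenated phenyl on C4; ring E = the oxygenated phenyl ketone ring; C1' = the side-chain CHMe on C5.
2. Last C–C disconnection: the malonyl unit C1–C2–C3 of ring B is removed from the finished macrocycle ([3+3] annulation, bonds C1–C9a and C3–C3a), leaving phenol 20. The enabling feature: in 20, C9a–H of ring A (ortho to the free C9–OH, para to the C7 ether oxygen) and the styrene C3a–H of ring C sit peri across C9b as a C,C-1,3-dinucleophile, and the neighbouring C9–OH can carry the malonyl unit in as an ester and is released when the acyl group moves to carbon.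
3. Ten-membered ring: intramolecular SNAr etherification (C7–O to ring E). Ring C: McMurry coupling (C3a=C4) of a keto aldehyde.
4. Stereocentres: C6 by copper-catalysed asymmetric methyl 1,4-addition; C5 and C1' by a substrate-controlled Michael addition of a Z lithium enolate to an E enone.
5. Order of ring formation: rings A, D and E are bought; ring C (step 11), macrocycle (step 13), ring B (step 14); O-demethylation last.

Key step: step 14

Remark on the chemistry: the 3-hydroxyphenalen-1-one unit is a vinylogous acid and is aimed at in the tautomer drawn, with which its other enol forms equilibrate; the labels of line 1 are used for all intermediates.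

**Route**

Step 1
Reactants: 1 5-bromobenzene-1,3-diol
Product: 2 2-bromo-4,6-dihydroxybenzaldehyde
Conditions: POCl3, DMF, MeCN, 0 °C → rt; then H2O, 50 °C
Reagents that add atoms: N,N-dimethylformamide CN(C)C=O; water O
Why: Vilsmeier–Haack formylation of a resorcinol should go ortho to one hydroxyl and para to the other (the carbon beside bromine), as with resorcinol itself, and not between the two hydroxyls.

Step 2
Reactants: 2 2-bromo-4,6-dihydroxybenzaldehyde
Product: 3 2-bromo-4,6-bis(methoxymethoxy)benzaldehyde
Conditions: MOMCl (excess), iPr2NEt, CH2Cl2, 0 °C → rt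
Reagents that add atoms: chloromethyl methyl ether COCCl
Why: O-alkylation of both phenols (the hydrogen-bonded ortho hydroxyl needs the excess) gives acetal ethers that withstand the bases, organometallics and low-valent titanium used later.

Step 3
Reactants: 3 2-bromo-4,6-bis(methoxymethoxy)benzaldehyde
Product: 4 (E)-3-[2-bromo-4,6-bis(methoxymethoxy)phenyl]prop-2-enoic acid
Conditions: malonic acid, pyridine, piperidine (cat.), 90 °C
Reagents that add atoms: malonic acid OC(=O)CC(=O)O
Why: Knoevenagel–Doebner condensation with decarboxylation gives the E acid, and the acetal ethers are stable to the amine medium.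

Step 4
Reactants: 4 (E)-3-[2-bromo-4,6-bis(methoxymethoxy)phenyl]prop-2-enoic acid
Product: 5 S-ethyl (E)-3-[2-bromo-4,6-bis(methoxymethoxy)phenyl]prop-2-enethioate
Conditions: EtSH, EDC·HCl, DMAP (cat.), CH2Cl2, 0 °C → rt
Reagents that add atoms: ethanethiol CCS
Why: Carbodiimide (Steglich-type) thioesterification gives the acceptor class for which copper-catalysed methyl Grignard 1,4-addition to β-aryl substrates is established.

Step 5
Reactants: 5 S-ethyl (E)-3-[2-bromo-4,6-bis(methoxymethoxy)phenyl]prop-2-enethioate
Product: 6 S-ethyl (3R)-3-[2-bromo-4,6-bis(methoxymethoxy)phenyl]butanethioate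
Conditions: MeMgBr, CuI (3 mol %), (S)-Tol-BINAP (3.3 mol %), tBuOMe, −70 °C
Reagents that add atoms: methylmagnesium bromide C[Mg]Br
Why: Copper-catalysed asymmetric conjugate addition of a Grignard reagent to an α,β-unsaturated thioester, in which the chiral bisphosphine–copper complex selects the alkene face and should set C6 as R (the antipodal ligand is taken if the sense of induction is the opposite one).

Step 6
Reactants: 6 S-ethyl (3R)-3-[2-bromo-4,6-bis(methoxymethoxy)phenyl]butanethioate; 7 1,3-dimethoxybenzene
Product: 9 (3R)-3-[2-bromo-4,6-bis(methoxymethoxy)phenyl]-1-(2,6-dimethoxyphenyl)butan-1-one, via 2,6-dimethoxyphenyllithium 8 (not isolated)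
Conditions: 7, nBuLi, THF, 0 °C → rt; then 6, −78 °C → −30 °C
Reagents that add atoms: none
Why: Directed ortho-lithiation between the two methoxy groups, then acyl substitution at the thioester; the doubly ortho-substituted ketone should resist a second addition, and C6, β to the carbonyl, is not touched.

Step 7
Reactants: 10 1-fluoro-3-methoxybenzene; 11 (E)-but-2-enal
Product: 13 (E)-1-(2-fluoro-6-methoxyphenyl)but-2-en-1-ol (racemic), via 2-fluoro-6-methoxyphenyllithium 12 (not isolated)
Conditions: nBuLi, THF, −78 °C; then 11, −78 °C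
Reagents that add atoms: none
Why: Directed ortho-lithiation at the carbon flanked by F and OMe (kept at −78 °C so that no aryne forms), then 1,2-addition to the enal; the carbinol centre is removed in step 8.

Step 8
Reactants: 13 (E)-1-(2-fluoro-6-methoxyphenyl)but-2-en-1-ol
Product: 14 (E)-1-(2-fluoro-6-methoxyphenyl)but-2-en-1-one
Conditions: Dess–Martin periodinane, NaHCO3, CH2Cl2, 0 °C → rt
Reagents that add atoms: none
Why: Hypervalent iodine oxidation of the allylic benzylic alcohol gives the E enone without touching the alkene geometry.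

Step 9
Reactants: 9 (3R)-3-[2-bromo-4,6-bis(methoxymethoxy)phenyl]-1-(2,6-dimethoxyphenyl)butan-1-one; 14 (E)-1-(2-fluoro-6-methoxyphenyl)but-2-en-1-one
Product: 16 (2R,3S)-2-[(1R)-1-[2-bromo-4,6-bis(methoxymethoxy)phenyl]ethyl]-1-(2,6-dimethoxyphenyl)-5-(2-fluoro-6-methoxyphenyl)-3-methylpentane-1,5-dione, via lithium (Z)-enolate 15 (not isolated)
Conditions: LiN(iPr)2, THF, −78 °C; then 14, −78 °C; NH4Cl at −78 °C
Reagents that add atoms: none
Why: Michael addition of a ketone lithium enolate to an enone: the aryl ketone gives the Z enolate, the crowded carbonyl of 14 directs 1,4-addition, the Z enolate with an E enone should give the anti C5/C1' relationship through the chelated transition state, and allylic 1,3-strain (C6–H eclipsing the enolate) should bring the enone to the face anti to ring A, which together set C5 as R and C1' as S.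

Step 10
Reactants: 16 (2R,3S)-2-[(1R)-1-[2-bromo-4,6-bis(methoxymethoxy)phenyl]ethyl]-1-(2,6-dimethoxyphenyl)-5-(2-fluoro-6-methoxyphenyl)-3-methylpentane-1,5-dione
Product: 17 (2R,3S)-2-[(1R)-1-[2-formyl-4,6-bis(methoxymethoxy)phenyl]ethyl]-1-(2,6-dimethoxyphenyl)-5-(2-fluoro-6-methoxyphenyl)-3-methylpentane-1,5-dione
Conditions: Pd(PPh3)4 (5 mol %), CO (3 bar), Bu3SnH (slow addition), PhMe, 60 °C
Reagents that add atoms: carbon monoxide [C-]#[O+]
Why: Palladium-catalysed reductive carbonylation (oxidative addition of zerovalent palladium into C–Br, CO insertion, hydride transfer from tin) installs the future C3a as an aldehyde under neutral conditions that should leave the epimerisable 1,5-diketone untouched.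

Step 11
Reactants: 17 (2R,3S)-2-[(1R)-1-[2-formyl-4,6-bis(methoxymethoxy)phenyl]ethyl]-1-(2,6-dimethoxyphenyl)-5-(2-fluoro-6-methoxyphenyl)-3-methylpentane-1,5-dione
Product: 18 (3S)-3-[(1R,2R)-3-(2,6-dimethoxyphenyl)-6,8-bis(methoxymethoxy)-1-methyl-1,2-dihydronaphthalen-2-yl]-1-(2-fluoro-6-methoxyphenyl)butan-1-one
Conditions: TiCl4, Zn, pyridine, THF, reflux, slow addition of 17
Reagents that add atoms: none
Why: McMurry coupling: low-valent titanium should couple the aldehyde with the ring D ketone five atoms away (six-membered ring C, C3a=C4), whereas the ring E ketone has no partner within reach of a small ring and is shielded by two ortho substituents; no stereocentre is formed and C5 loses its acidity.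

Step 12
Reactants: 18 (3S)-3-[(1R,2R)-3-(2,6-dimethoxyphenyl)-6,8-bis(methoxymethoxy)-1-methyl-1,2-dihydronaphthalen-2-yl]-1-(2-fluoro-6-methoxyphenyl)butan-1-one
Product: 19 (3S)-3-[(1R,2R)-3-(2,6-dimethoxyphenyl)-6,8-dihydroxy-1-methyl-1,2-dihydronaphthalen-2-yl]-1-(2-fluoro-6-methoxyphenyl)butan-1-one
Conditions: HCl (3 M aq.), MeOH, THF, 45 °C
Reagents that add atoms: none
Why: Acid-catalysed acetal exchange removes both methoxymethyl groups under conditions too mild to cleave the methyl ethers or protonate the styrene to a useful extent.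

Step 13
Reactants: 19 (3S)-3-[(1R,2R)-3-(2,6-dimethoxyphenyl)-6,8-dihydroxy-1-methyl-1,2-dihydronaphthalen-2-yl]-1-(2-fluoro-6-methoxyphenyl)butan-1-one
Product: 20 macrocyclic phenol (5R,6R,1'S): 19 after loss of HF, the C7 oxygen of ring A bonded to the former C–F carbon of ring E (ten-membered aryl ether ketone); C9–OH free; rings D and E as methyl ethers
Conditions: Cs2CO3, DMF (0.002 M), 90 °C
Reagents that add atoms: none
Why: Intramolecular SNAr etherification (addition–elimination at the fluorine-bearing carbon ortho to the ketone) at high dilution; only the C7 phenoxide can reach ring E, because the C9 phenoxide is para to the tether, so C9–OH stays free for step 14.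

Step 14
Reactants: 20 macrocyclic phenol (5R,6R,1'S)
Product: 23 tri-O-methyl ether of the target (ring D as 2,6-dimethoxyphenyl; ring E as methoxyphenyl; C3–OH and C9–OH free), via aryl hydrogen malonate 21 (not isolated), via 4-hydroxycoumarin 22 (not isolated)
Conditions: Meldrum's acid, PhMe, 100 °C; evaporate; Eaton's reagent (P2O5 in MeSO3H), 60 °C → 85 °C
Reagents that add atoms: Meldrum's acid (2,2-dimethyl-1,3-dioxane-4,6-dione) CC1(C)OC(=O)CC(=O)O1
Why: Proposed new method: the free C9 phenol opens Meldrum's acid to the aryl hydrogen malonate 21, and in Eaton's reagent its acylium closes on C9a to the 4-hydroxycoumarin 22 (six-membered lactone ring by Friedel–Crafts acylation ortho to the ester oxygen and para to the C7 ether oxygen, the known Meldrum's acid/Eaton's reagent coumarin synthesis). On further heating the lactone C–O bond should ionise as in a Fries rearrangement, the C1 acyl arm turns about the C9a–C1 bond, and the acylium (an aroylketene equivalent) attacks the peri styrene carbon C3a, closing ring B by a six-membered Friedel–Crafts-type acylation of the alkene (cation at C4 stabilised by ring D, then loss of the C3a proton), after which the β-diketone enolises to the 3-hydroxyphenalen-1-one and the C9 phenol is free again. Closest known reaction types are the Fries rearrangement of lactones (dihydrocoumarin to hydroxyindanones), phenol acylation by carboxylic acids in Eaton's reagent, and the Darzens–Nenitzescu acylation of styrenes; the transfer of a coumarin acyl group to a peri alkene carbon has not been shown. No stereocentre is formed, and C5, C6 and C1' stay outside the reacting system as long as protonation of the C3a=C4 bond is not followed by proton loss from C5. The step needs chemoselectivity against the electron-rich rings D and E and regioselectivity for C9a over C8: the ester tether makes both C–C bond formations intramolecular, coumarin closure para to an alkoxy group is the normal course for 3-alkoxyphenols, and an acyl group on C8 cannot reach C3a, so the acyl transfers, reversible under Fries conditions, should drain into 23.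

Step 15
Reactants: 23 tri-O-methyl ether of the target
Product: 24 CNP0225737.1 (target; 5R,6R,1'S)
Conditions: BBr3, CH2Cl2, −78 °C → 0 °C; then MeOH, H2O
Reagents that add atoms: none
Why: Lewis acid cleavage of the three aryl methyl ethers with BBr3, which should leave the diaryl ether, the ketones, the vinylogous acid and the three stereocentres unchanged.

**Compound list**

1 | 5-bromobenzene-1,3-diol | Oc1cc(O)cc(Br)c1 | starting material
2 | 2-bromo-4,6-dihydroxybenzaldehyde | Oc1cc(O)c(C=O)c(Br)c1 | intermediate
3 | 2-bromo-4,6-bis(methoxymethoxy)benzaldehyde | COCOc1cc(OCOC)c(C=O)c(Br)c1 | intermediate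
4 | (E)-3-[2-bromo-4,6-bis(methoxymethoxy)phenyl]prop-2-enoic acid | OC(=O)/C=C/c1c(OCOC)cc(OCOC)cc1Br | intermediate
5 | S-ethyl (E)-3-[2-bromo-4,6-bis(methoxymethoxy)phenyl]prop-2-enethioate | CCSC(=O)/C=C/c1c(OCOC)cc(OCOC)cc1Br | intermediate
6 | S-ethyl (3R)-3-[2-bromo-4,6-bis(methoxymethoxy)phenyl]butanethioate | CCSC(=O)C[C@@H](C)c1c(OCOC)cc(OCOC)cc1Br | intermediate
7 | 1,3-dimethoxybenzene | COc1cccc(OC)c1 | starting material
8 | 2,6-dimethoxyphenyllithium (not isolated) | COc1cccc(OC)c1[Li] | intermediate
9 | (3R)-3-[2-bromo-4,6-bis(methoxymethoxy)phenyl]-1-(2,6-dimethoxyphenyl)butan-1-one | COc1cccc(OC)c1C(=O)C[C@@H](C)c1c(OCOC)cc(OCOC)cc1Br | intermediate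
10 | 1-fluoro-3-methoxybenzene | COc1cccc(F)c1 | starting material
11 | (E)-but-2-enal | C/C=C/C=O | starting material
12 | 2-fluoro-6-methoxyphenyllithium (not isolated) | COc1cccc(F)c1[Li] | intermediate
13 | (E)-1-(2-fluoro-6-methoxyphenyl)but-2-en-1-ol (racemic) | C/C=C/C(O)c1c(F)cccc1OC | intermediate
14 | (E)-1-(2-fluoro-6-methoxyphenyl)but-2-en-1-one | C/C=C/C(=O)c1c(F)cccc1OC | intermediate
15 | lithium (Z)-enolate of ketone 9 (not isolated) | [Li]O/C(=C\[C@@H](C)c1c(OCOC)cc(OCOC)cc1Br)c1c(OC)cccc1OC | intermediate
16 | (2R,3S)-2-[(1R)-1-[2-bromo-4,6-bis(methoxymethoxy)phenyl]ethyl]-1-(2,6-dimethoxyphenyl)-5-(2-fluoro-6-methoxyphenyl)-3-methylpentane-1,5-dione | C[C@@H](CC(=O)c1c(OC)cccc1F)[C@H]([C@@H](C)c1c(OCOC)cc(OCOC)cc1Br)C(=O)c1c(OC)cccc1OC | intermediate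
17 | (2R,3S)-2-[(1R)-1-[2-formyl-4,6-bis(methoxymethoxy)phenyl]ethyl]-1-(2,6-dimethoxyphenyl)-5-(2-fluoro-6-methoxyphenyl)-3-methylpentane-1,5-dione | C[C@@H](CC(=O)c1c(OC)cccc1F)[C@H]([C@@H](C)c1c(OCOC)cc(OCOC)cc1C=O)C(=O)c1c(OC)cccc1OC | intermediate
18 | (3S)-3-[(1R,2R)-3-(2,6-dimethoxyphenyl)-6,8-bis(methoxymethoxy)-1-methyl-1,2-dihydronaphthalen-2-yl]-1-(2-fluoro-6-methoxyphenyl)butan-1-one | C[C@@H](CC(=O)c1c(OC)cccc1F)[C@@H]1[C@@H](C)c2c(OCOC)cc(OCOC)cc2C=C1c1c(OC)cccc1OC | intermediate
19 | (3S)-3-[(1R,2R)-3-(2,6-dimethoxyphenyl)-6,8-dihydroxy-1-methyl-1,2-dihydronaphthalen-2-yl]-1-(2-fluoro-6-methoxyphenyl)butan-1-one | C[C@@H](CC(=O)c1c(OC)cccc1F)[C@@H]1[C@@H](C)c2c(O)cc(O)cc2C=C1c1c(OC)cccc1OC | intermediate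
20 | macrocyclic phenol (5R,6R,1'S): ten-membered aryl ether ketone, C7–O bonded to ring E, C9–OH free, C9a–H and C3a–H present, rings D and E as methyl ethers | C[C@H]1CC(=O)c2c(OC)cccc2Oc2cc(O)cc3c2[C@H](C)[C@@H]1C(c1c(OC)cccc1OC)=C3 | intermediate
21 | aryl hydrogen malonate of 20 (C9–O–CO–CH2–CO2H; not isolated) | C[C@H]1CC(=O)c2c(OC)cccc2Oc2cc(OC(=O)CC(=O)O)cc3c2[C@H](C)[C@@H]1C(c1c(OC)cccc1OC)=C3 | intermediate
22 | 4-hydroxycoumarin fused at C9–O and C9a of 20 (not isolated) | C[C@H]1CC(=O)c2c(OC)cccc2Oc2cc4OC(=O)C=C(O)c4c3c2[C@H](C)[C@@H]1C(c1c(OC)cccc1OC)=C3 | intermediate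
23 | tri-O-methyl ether of the target (ring D 2,6-dimethoxy, ring E methoxy; C3–OH and C9–OH free) | C[C@H]1CC(=O)c2c(OC)cccc2Oc2cc(O)c3c4c2[C@H](C)[C@@H]1C(c1c(OC)cccc1OC)=C4C(O)=CC3=O | intermediate
24 | CNP0225737.1 | C[C@H]1CC(=O)c2c(O)cccc2Oc2cc(O)c3c4c2[C@H](C)[C@@H]1C(c1c(O)cccc1O)=C4C(O)=CC3=O | target

**Step count and risks**

Total step count: 15. Longest linear sequence: 13 (steps 1–6 and 9–15; steps 7 and 8 form the side branch to enone 14).

Steps most likely to fail:

Step 14. The acyl transfer may stop at the coumarin stage, or the hot acid may move the C3a=C4 double bond towards C5 and erode the C5 configuration. The fallback sets out from 20 and comes back at 24, building the malonyl unit stepwise with known reactions. Magnesium-mediated ortho-formylation of the phenol (MgCl2, Et3N, paraformaldehyde, MeCN, reflux) touches only the free-phenol ring and should go to C9a, giving the salicylaldehyde F1. MeI/K2CO3 gives its methyl ether F2, from which no lactone can form. Roskamp homologation (ethyl diazoacetate, SnCl2, CH2Cl2) gives the β-keto ester F3. Acid-mediated acylation of the styrene carbon C3a by the ester (Eaton's reagent, 40 °C) closes ring B to the 9-O-methyl phenalenone F4. BBr3 as in step 15 then cleaves four methyl ethers and gives 24.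

Step 13. Ring strain in the rigid dihydronaphthalene and the weak activation by the twisted ketone may let intermolecular etherification win over ring closure. The fallback sets out from 16 and comes back at 20, closing the ten-membered ring while the chain is still open and flexible and forming ring C afterwards. Acetal cleavage of 16 (HCl, MeOH) gives the diphenol F5. SNAr with Cs2CO3 in DMF at high dilution and the lowest workable temperature, to limit enolisation of the 1,5-diketone, gives the macrocyclic bromide F6. Reductive carbonylation as in step 10 gives the macrocyclic aldehyde F7. McMurry coupling as in step 11 then forms ring C across the macrocycle and gives 20.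

Step 11. Low-valent titanium may also reduce or couple the remote ring E ketone, or the coupling may stop at the pinacol because both carbonyl carbons are crowded. The fallback sets out from 17 and comes back at 18, replacing the reductive coupling by an intramolecular Wittig olefination. NaBH4 at −78 °C should reduce only the aldehyde, giving the benzylic alcohol F8. CBr4/PPh3 gives the benzylic bromide F9, and PPh3 in MeCN gives the phosphonium bromide F10. One equivalent of KOtBu at low temperature forms the semi-stabilised ylide, which closes the six-membered ring on the ring D ketone and gives 18.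

Further compounds
F1 | step 14 | salicylaldehyde: 20 with CHO on C9a | C[C@H]1CC(=O)c2c(OC)cccc2Oc2cc(O)c(C=O)c3c2[C@H](C)[C@@H]1C(c1c(OC)cccc1OC)=C3
F2 | step 14 | 9-O-methyl ether of F1 | C[C@H]1CC(=O)c2c(OC)cccc2Oc2cc(OC)c(C=O)c3c2[C@H](C)[C@@H]1C(c1c(OC)cccc1OC)=C3
F3 | step 14 | ethyl β-keto ester on C9a (C9a–CO–CH2–CO2Et), 9-O-methyl | C[C@H]1CC(=O)c2c(OC)cccc2Oc2cc(OC)c(C(=O)CC(=O)OCC)c3c2[C@H](C)[C@@H]1C(c1c(OC)cccc1OC)=C3
F4 | step 14 | 9-O-methyl ether of 23 | C[C@H]1CC(=O)c2c(OC)cccc2Oc2cc(OC)c3c4c2[C@H](C)[C@@H]1C(c1c(OC)cccc1OC)=C4C(O)=CC3=O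
F5 | step 13 | diphenol of 16 (both methoxymethyl groups removed) | C[C@@H](CC(=O)c1c(OC)cccc1F)[C@H]([C@@H](C)c1c(O)cc(O)cc1Br)C(=O)c1c(OC)cccc1OC
F6 | step 13 | macrocyclic aryl ether bromide with the ring D ketone still in place | C[C@H]1CC(=O)c2c(OC)cccc2Oc2cc(O)cc(Br)c2[C@H](C)[C@@H]1C(=O)c1c(OC)cccc1OC
F7 | step 13 | macrocyclic aryl ether aldehyde (CHO in place of Br in F6) | C[C@H]1CC(=O)c2c(OC)cccc2Oc2cc(O)cc(C=O)c2[C@H](C)[C@@H]1C(=O)c1c(OC)cccc1OC
F8 | step 11 | benzylic alcohol (CH2OH in place of CHO in 17) | C[C@@H](CC(=O)c1c(OC)cccc1F)[C@H]([C@@H](C)c1c(OCOC)cc(OCOC)cc1CO)C(=O)c1c(OC)cccc1OC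
F9 | step 11 | benzylic bromide (CH2Br in place of CHO in 17) | C[C@@H](CC(=O)c1c(OC)cccc1F)[C@H]([C@@H](C)c1c(OCOC)cc(OCOC)cc1CBr)C(=O)c1c(OC)cccc1OC
F10 | step 11 | benzylic triphenylphosphonium bromide | C[C@@H](CC(=O)c1c(OC)cccc1F)[C@H]([C@@H](C)c1c(OCOC)cc(OCOC)cc1C[P+](c1ccccc1)(c1ccccc1)c1ccccc1)C(=O)c1c(OC)cccc1OC.[Br-]
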